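The key step exploits the cyclopentane's C1 oxygen next to its vicinal quaternary carbons C2 (CH3, cyclohexyl) and C3 (gem-dimethyl). The C2–C3 bond is formed by an acid-triggered protio-semipinacol 1,2-shift that expands a 3-bromo-2,2-dimethylcyclobutanol into the cyclopentanone: one operation builds the ring, the C2 stereocentre and the C1 carbonyl, while the C4 bromide relays its configuration through the carbinol carbon. The precursor is a 2-propenyl unit flanked by that cyclobutanol and by the cyclohexane ring masked as a bromo-7-oxabicyclo[2.2.1]heptane, a temporary ether bridge that sets the ring C–Br centre, blocks bridgehead ionisation and is finally opened to the tertiary chloride.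

Key step: step 12

Remark: locants C1–C5 are those of the cyclopentanol ring of the target (C1 carbinol, C2 quaternary, C3 CMe2, C4 CHBr), primed locants those of the cyclohexane. The antipode of the ammonium catalyst in step 2 is assumed to be the one that gives the (R)-adduct; both antipodes are accessible.

Step 1
Reactants: 1 2,2-dimethyl-1,3-dioxan-5-one; 2 4-methoxybenzoyl chloride
Product: 4 2-[(4-methoxybenzoyl)oxy]prop-2-enal, via dioxinyl enol ester 3 (not isolated)
Conditions: Et3N, DMAP (cat.), CH2Cl2, 0 °C → rt; then toluene, 110 °C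
Reagents that add atoms: none
Why: O-acylation of the dioxanone enol gives the 1,3-dioxin-5-yl ester, which on heating loses acetone in a retro-hetero-Diels–Alder reaction to unmask the 2-acyloxyacrolein dienophile.

Step 2
Reactants: 4 2-[(4-methoxybenzoyl)oxy]prop-2-enal; 5 isoprene
Product: 6 (R)-1-formyl-4-methylcyclohex-3-en-1-yl 4-methoxybenzoate
Conditions: chiral primary ammonium salt (dipeptide-derived triamine·C6F5SO3H, 10 mol %), EtNO2, rt
Reagents that add atoms: none
Why: iminium-catalysed enantioselective Diels–Alder reaction of a 2-acyloxyacrolein, in which the diene methyl group directs the "para" adduct and the catalyst shields one face of the iminium ion, setting the oxygenated quaternary carbon (later C1') as R.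

Step 3
Reactants: 6 (R)-1-formyl-4-methylcyclohex-3-en-1-yl 4-methoxybenzoate
Product: 7 (1R)-1-(1-hydroxyethyl)-4-methylcyclohex-3-en-1-ol (both side-chain epimers)
Conditions: MeMgBr (4 equiv), THF, −78 → 0 °C; aq NH4Cl
Reagents that add atoms: methylmagnesium bromide, C[Mg]Br
Why: Grignard addition to the aldehyde brings in the carbon that becomes the C2 methyl group while excess reagent cleaves the aryl ester by double addition, the side-chain carbinol configuration being irrelevant because it is oxidised in step 4.

Step 4
Reactants: 7 (1R)-1-(1-hydroxyethyl)-4-methylcyclohex-3-en-1-ol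
Product: 8 (R)-1-(1-hydroxy-4-methylcyclohex-3-en-1-yl)ethan-1-one
Conditions: IBX, DMSO, rt
Reagents that add atoms: none
Why: IBX oxidises the secondary hydroxyl of the 1,2-diol to the ketone without glycol cleavage and leaves the tertiary alcohol and the ring alkene untouched.

Step 5
Reactants: 8 (R)-1-(1-hydroxy-4-methylcyclohex-3-en-1-yl)ethan-1-one
Product: 9 N'-[(1E)-1-[(1R)-1-hydroxy-4-methylcyclohex-3-en-1-yl]ethylidene]-2,4,6-tri(propan-2-yl)benzenesulfonohydrazide
Conditions: 2,4,6-triisopropylbenzenesulfonohydrazide, THF, rt
Reagents that add atoms: 2,4,6-triisopropylbenzenesulfonohydrazide, CC(C)c1cc(C(C)C)c(S(=O)(=O)NN)c(C(C)C)c1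
Why: condensation of the methyl ketone with the sulfonyl hydrazide gives the hydrazone needed for the Shapiro reaction, the triisopropylphenyl group preventing ortho-lithiation later.

Step 6
Reactants: 10 2-methylpropanoyl chloride; 11 ethoxyethyne
Product: 13 3-ethoxy-4,4-dimethylcyclobut-2-en-1-one, via dimethylketene 12 (not isolated)
Conditions: Et3N, Et2O, 0 °C → rt
Reagents that add atoms: none
Why: dehydrochlorination gives dimethylketene, which undergoes regioselective [2+2] cycloaddition with the ynol ether (carbonyl carbon to the unsubstituted alkyne carbon) to the vinylogous ester.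

Step 7
Reactants: 13 3-ethoxy-4,4-dimethylcyclobut-2-en-1-one
Product: 15 4,4-dimethylcyclobut-2-en-1-one, via ethoxycyclobutenol 14 (not isolated)
Conditions: LiAlH4, Et2O, −20 °C; then 1 M H2SO4, 0 °C
Reagents that add atoms: water, O
Why: 1,2-reduction of the vinylogous ester followed by acid hydrolysis with allylic transposition (the carbinol oxygen leaves as water, water adds at the ethoxy carbon, ethanol is lost) gives the cyclobutenone with the gem-dimethyl carbon next to the carbonyl.

Step 8
Reactants: 15 4,4-dimethylcyclobut-2-en-1-one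
Product: 16 rac-3-bromo-2,2-dimethylcyclobutan-1-one
Conditions: HBr (33 % in AcOH, 1.1 equiv), CH2Cl2, −20 → 0 °C
Reagents that add atoms: hydrogen bromide, Br
Why: conjugate hydrobromination of the strained enone places bromine on the β-carbon next to the gem-dimethyl carbon.

Step 9
Reactants: 16 rac-3-bromo-2,2-dimethylcyclobutan-1-one
Product: 17 (S)-3-bromo-2,2-dimethylcyclobutan-1-one
Conditions: (R)-Me-CBS (15 mol %), BH3·SMe2 (0.6 equiv), THF, −30 °C; MeOH; chromatography
Reagents that add atoms: none
Why: kinetic resolution by CBS reduction, in which the catalyst-preferred hydride face (CMe2 as large flank, CH2 as small) coincides with the substrate-preferred face anti to C–Br only for the (R)-ketone, so that enantiomer is reduced to the cis-bromohydrin and the mismatched (S)-ketone should be recovered.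

Step 10
Reactants: 9 the trisylhydrazone; 17 (S)-3-bromo-2,2-dimethylcyclobutan-1-one
Product: 19 (1S,3S)-3-bromo-1-{1-[(1R)-1-hydroxy-4-methylcyclohex-3-en-1-yl]ethenyl}-2,2-dimethylcyclobutan-1-ol, via vinyllithium alkoxide 18 (not isolated)
Conditions: n-BuLi (3.2 equiv), THF, −78 → 0 °C; then 17, −78 °C; aq NH4Cl, −78 °C
Reagents that add atoms: none
Why: Shapiro reaction, in which the trianion loses sulfinate and dinitrogen to give the 2-propenyllithium (the neighbouring oxygen is a lithium alkoxide, so no β-elimination), which adds to the strained ketone anti to the 3-bromo substituent and so sets the carbinol centre with hydroxyl cis to bromine.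

Step 11
Reactants: 19 the dienyl diol
Product: 20 (1S,3S)-3-bromo-1-{1-[(1S,2S,4R)-2-bromo-1-methyl-7-oxabicyclo[2.2.1]heptan-4-yl]ethenyl}-2,2-dimethylcyclobutan-1-ol
Conditions: NBS (1.05 equiv), CH2Cl2, −40 → −20 °C, dark
Reagents that add atoms: N-bromosuccinimide, O=C1CCC(=O)N1Br
Why: bromoetherification of the more electron-rich trisubstituted ring alkene, in which only the bromonium ion anti to the tertiary hydroxyl can be captured transannularly at the methyl-bearing carbon (Markovnikov), so the C3' bromide is set trans to oxygen and the ring alkene and C1' hydroxyl are masked in one stroke.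

Step 12
Reactants: 20 the bromo-ether alkenylcyclobutanol
Product: 21 (2R,4S)-4-bromo-2-[(1S,2S,4R)-2-bromo-1-methyl-7-oxabicyclo[2.2.1]heptan-4-yl]-2,3,3-trimethylcyclopentan-1-one
Conditions: Tf2NH (10 mol %), CH2Cl2, −40 → 0 °C
Reagents that add atoms: none
Why: Protonation of the terminal CH2 of the 2-propenyl unit develops tertiary cationic character at the carbon between the bridgehead and the carbinol carbon, and the aligned ring bond from the carbinol carbon to the CMe2 carbon migrates to it as the carbinol oxygen becomes the carbonyl, a protio-semipinacol ring expansion driven by relief of four-ring strain. The closest known reaction type is the Brønsted-acid-promoted semipinacol expansion of 1-(alk-1-en-2-yl)cyclobutanols to 2,2-disubstituted cyclopentanones. No ring is closed by cyclisation: the five-membered ring arises from the four-membered one by a suprafacial [1,2]-carbon shift with retention at the migrating CMe2 carbon. The new quaternary stereocentre C2 is controlled by the cyclobutanol carbon (set anti to C–Br in step 10): in the bridged, bicyclo[2.1.0]pentane-like transition state the bulky oxabicyclic bridgehead sits exo, next to the small carbinol oxygen, and the methyl group sits endo over the four-membered ring, which places the bicycle cis to bromine in the product. The step needs migration of the more substituted CMe2 carbon rather than the ring CH2 (the carbon that better carries positive charge) and chemoselectivity for this pathway, which is secured because the 2-propenyl group is the only alkene left and the adjacent bridgehead C–O can neither ionise nor take part in a competing shift (anti-Bredt strain). The β-bromo ketone is kept cold and away from base.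

Step 13
Reactants: 21 the cyclopentanone
Product: 22 (1R,2S,4S)-4-bromo-2-[(1S,2S,4R)-2-bromo-1-methyl-7-oxabicyclo[2.2.1]heptan-4-yl]-2,3,3-trimethylcyclopentan-1-ol
Conditions: NaBH4, CeCl3·7H2O, MeOH, −40 °C
Reagents that add atoms: none
Why: Luche reduction, in which hydride attacks from the methyl face of C2, anti to the oxabicyclic substituent and to the C4 bromide, so the C1 hydroxyl ends cis to both, and the C1' oxygen being still an ether rules out retro-aldol cleavage.

Step 14
Reactants: 22 the bromo-ether cyclopentanol
Product: 23 (1R,2S,4S)-4-bromo-2-[(1R,3S,4S)-3-bromo-4-chloro-1-hydroxy-4-methylcyclohexyl]-2,3,3-trimethylcyclopentan-1-ol (target)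
Conditions: BCl3 (2.5 equiv), CH2Cl2, −78 → −30 °C; then MeOH, aq NaHCO3
Reagents that add atoms: boron trichloride, ClB(Cl)Cl
Why: boron trihalide ether cleavage, in which boron bound to the C1 oxygen chelates the bridging oxygen, the tertiary methyl-bearing C–O bond ionises with help from the antiperiplanar C–Br (bromonium ion), and chloride enters anti to bromine on the face the oxygen leaves (net retention), giving C4'–Cl cis to the C1' hydroxyl and trans to C3'–Br, after which hydrolysis of the cyclic borate frees the diol.

Compound list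
1 | 2,2-dimethyl-1,3-dioxan-5-one | CC1(C)OCC(=O)CO1 | starting material
2 | 4-methoxybenzoyl chloride | COc1ccc(cc1)C(Cl)=O | starting material
3 | 2,2-dimethyl-4H-1,3-dioxin-5-yl 4-methoxybenzoate | CC1(C)OCC(OC(=O)c2ccc(OC)cc2)=CO1 | intermediate
4 | 2-[(4-methoxybenzoyl)oxy]prop-2-enal | C=C(C=O)OC(=O)c1ccc(OC)cc1 | intermediate
5 | isoprene | C=CC(C)=C | starting material
6 | (R)-1-formyl-4-methylcyclohex-3-en-1-yl 4-methoxybenzoate | O=C[C@]1(OC(=O)c2ccc(OC)cc2)CC=C(C)CC1 | intermediate
7 | (1R)-1-(1-hydroxyethyl)-4-methylcyclohex-3-en-1-ol | CC(O)[C@]1(O)CC=C(C)CC1 | intermediate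
8 | (R)-1-(1-hydroxy-4-methylcyclohex-3-en-1-yl)ethan-1-one | CC(=O)[C@]1(O)CC=C(C)CC1 | intermediate
9 | N'-[(1E)-1-[(1R)-1-hydroxy-4-methylcyclohex-3-en-1-yl]ethylidene]-2,4,6-tri(propan-2-yl)benzenesulfonohydrazide | C/C(=N\NS(=O)(=O)c1c(C(C)C)cc(C(C)C)cc1C(C)C)[C@]1(O)CC=C(C)CC1 | intermediate
10 | 2-methylpropanoyl chloride | CC(C)C(Cl)=O | starting material
11 | ethoxyethyne | CCOC#C | starting material
12 | dimethylketene | CC(C)=C=O | intermediate
13 | 3-ethoxy-4,4-dimethylcyclobut-2-en-1-one | CCOC1=CC(=O)C1(C)C | intermediate
14 | 3-ethoxy-4,4-dimethylcyclobut-2-en-1-ol | CCOC1=CC(O)C1(C)C | intermediate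
15 | 4,4-dimethylcyclobut-2-en-1-one | CC1(C)C=CC1=O | intermediate
16 | rac-3-bromo-2,2-dimethylcyclobutan-1-one | CC1(C)C(Br)CC1=O | intermediate
17 | (S)-3-bromo-2,2-dimethylcyclobutan-1-one | O=C1C[C@H](Br)C1(C)C | intermediate
18 | lithium (1R)-1-(1-lithioethenyl)-4-methylcyclohex-3-en-1-olate | C=C([Li])[C@]1(O[Li])CC=C(C)CC1 | intermediate
19 | (1S,3S)-3-bromo-1-{1-[(1R)-1-hydroxy-4-methylcyclohex-3-en-1-yl]ethenyl}-2,2-dimethylcyclobutan-1-ol | C=C([C@]1(O)CC=C(C)CC1)[C@@]1(O)C[C@H](Br)C1(C)C | intermediate
20 | (1S,3S)-3-bromo-1-{1-[(1S,2S,4R)-2-bromo-1-methyl-7-oxabicyclo[2.2.1]heptan-4-yl]ethenyl}-2,2-dimethylcyclobutan-1-ol | C=C([C@]12CC[C@](C)(O1)[C@@H](Br)C2)[C@@]1(O)C[C@H](Br)C1(C)C | intermediate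
21 | (2R,4S)-4-bromo-2-[(1S,2S,4R)-2-bromo-1-methyl-7-oxabicyclo[2.2.1]heptan-4-yl]-2,3,3-trimethylcyclopentan-1-one | CC1(C)[C@@H](Br)CC(=O)[C@@]1(C)[C@]12CC[C@](C)(O1)[C@@H](Br)C2 | intermediate
22 | (1R,2S,4S)-4-bromo-2-[(1S,2S,4R)-2-bromo-1-methyl-7-oxabicyclo[2.2.1]heptan-4-yl]-2,3,3-trimethylcyclopentan-1-ol | CC1(C)[C@@H](Br)C[C@@H](O)[C@@]1(C)[C@]12CC[C@](C)(O1)[C@@H](Br)C2 | intermediate
23 | (1R,2S,4S)-4-bromo-2-[(1R,3S,4S)-3-bromo-4-chloro-1-hydroxy-4-methylcyclohexyl]-2,3,3-trimethylcyclopentan-1-ol | CC1(C)[C@@H](Br)C[C@@H](O)[C@@]1(C)[C@@]1(O)CC[C@](C)(Cl)[C@@H](Br)C1 | target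

Total step count: 14
Longest linear sequence: 10 steps (steps 1–5, then 10–14)

Steps most likely to fail

Step 12 (key step). The ring CH2 carbon may migrate instead of the CMe2 carbon, the shift may occur on the other face of the cationic carbon, or the acid may ionise the tertiary ether or induce loss of HBr from the β-bromo ketone before the alkene is protonated. Fallback: starting from 20, the ring expansion is triggered under neutral conditions by an iodonium ion (N-iodosuccinimide, CH2Cl2, −20 °C), a halo-semipinacol that should give (2S,4S)-4-bromo-2-[(1S,2S,4R)-2-bromo-1-methyl-7-oxabicyclo[2.2.1]heptan-4-yl]-2-(iodomethyl)-3,3-dimethylcyclopentan-1-one F1. Its ketone is reduced first (NaBH4, CeCl3·7H2O, MeOH, −40 °C), so that no radical 1,2-acyl shift (Dowd–Beckwith) can follow, to the iodo alcohol (1R,2R,4S)-4-bromo-2-[(1S,2S,4R)-2-bromo-1-methyl-7-oxabicyclo[2.2.1]heptan-4-yl]-2-(iodomethyl)-3,3-dimethylcyclopentan-1-ol F2. The neopentyl iodide is then removed with (Me3Si)3SiH and Et3B/air at −20 °C, where C–I abstraction should be much faster than abstraction from the secondary bromides. This gives 22, where the route is rejoined.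

Step 14. The other bridgehead C–O bond may cleave with a Wagner–Meerwein shift, the tertiary cation may lose a proton, or chloride may enter without bromine participation and give the wrong relative configuration; the opened product may also re-close to the ether. Fallback: starting from 22, an acylative cleavage is used instead of the boron chelate. Acetyl chloride with catalytic ZnCl2 (CH2Cl2, 0 °C) should acetylate the C1 hydroxyl and open the bridging ether through its acyloxonium ion, the oxygen leaving as a non-nucleophilic tertiary acetate, to give (1R,2S,4S)-2-[(1R,3S,4S)-1-acetoxy-3-bromo-4-chloro-4-methylcyclohexyl]-4-bromo-2,3,3-trimethylcyclopentyl acetate F3. Both acetates are then removed reductively with DIBAL-H (CH2Cl2, −78 °C), which avoids base, to arrive at 23.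

Step 9. The rate difference between the two ketone enantiomers may be too small, so that the recovered ketone is of low enantiomeric purity or is over-reduced. Fallback: starting from 16, the racemate is reduced completely (NaBH4, MeOH, −20 °C; hydride anti to bromine) to rac-cis-3-bromo-2,2-dimethylcyclobutan-1-ol F4. Lipase-catalysed acylation (immobilised Candida antarctica lipase B, vinyl acetate, MTBE) should, by the usual size rule for secondary alcohols, acylate the enantiomer with the (1R) carbinol to give (1R,3S)-3-bromo-2,2-dimethylcyclobutyl acetate F5, leaving the (1S,3R)-alcohol behind. After separation, methanolysis (K2CO3, MeOH, 0 °C) gives (1R,3S)-3-bromo-2,2-dimethylcyclobutan-1-ol F6, and Dess–Martin oxidation (NaHCO3, CH2Cl2) returns to 17.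

Further compounds
F1 | step 12 | (2S,4S)-4-bromo-2-[(1S,2S,4R)-2-bromo-1-methyl-7-oxabicyclo[2.2.1]heptan-4-yl]-2-(iodomethyl)-3,3-dimethylcyclopentan-1-one | CC1(C)[C@@H](Br)CC(=O)[C@@]1(CI)[C@]12CC[C@](C)(O1)[C@@H](Br)C2
F2 | step 12 | (1R,2R,4S)-4-bromo-2-[(1S,2S,4R)-2-bromo-1-methyl-7-oxabicyclo[2.2.1]heptan-4-yl]-2-(iodomethyl)-3,3-dimethylcyclopentan-1-ol | CC1(C)[C@@H](Br)C[C@@H](O)[C@@]1(CI)[C@]12CC[C@](C)(O1)[C@@H](Br)C2
F3 | step 14 | (1R,2S,4S)-2-[(1R,3S,4S)-1-acetoxy-3-bromo-4-chloro-4-methylcyclohexyl]-4-bromo-2,3,3-trimethylcyclopentyl acetate | CC1(C)[C@@H](Br)C[C@@H](OC(C)=O)[C@@]1(C)[C@@]1(OC(C)=O)CC[C@](C)(Cl)[C@@H](Br)C1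
F4 | step 9 | rac-cis-3-bromo-2,2-dimethylcyclobutan-1-ol (both enantiomers) | O[C@@H]1C[C@H](Br)C1(C)C.O[C@H]1C[C@@H](Br)C1(C)C
F5 | step 9 | (1R,3S)-3-bromo-2,2-dimethylcyclobutyl acetate | CC(=O)O[C@@H]1C[C@H](Br)C1(C)C
F6 | step 9 | (1R,3S)-3-bromo-2,2-dimethylcyclobutan-1-ol | O[C@@H]1C[C@H](Br)C1(C)C
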